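Readings and results come from a simulation with constants of no real substance, and the scatter is random.

Read the spring flask at 0.200 min and you already have 12% of target; read it at 2.50 min and you have 24%, with 27% of the starting material still there.

common to all: starting material 0.20 mM
- spring: partner 0.50 equiv; second substrate 1 equiv; protic impurity 0.040 mM; free catalyst 0.2 mol%; run made earlier
- winter: partner 0.50 equiv; second substrate 1 equiv; protic impurity 0.040 mM; free catalyst 0.28 mol%; run made earlier
- summer: partner 0.50 equiv; second substrate 1 equiv; protic impurity 0.040 mM; free catalyst 0.44 mol%; run made earlier
- west: partner 0.500 equiv; second substrate 1.00 equiv; protic impurity 0.0400 mM; free catalyst 0.2 mol%; a tube with plug flow, the mixed feed as stated, residence time 4.0 min; time 4.0 min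
- north-east: partner 0.500 equiv; second substrate 1.00 equiv; protic impurity 0.0400 mM; free catalyst 0.2 mol%; everything together in a closed stirred flask, run for 4.0 min; time 4.0 min
- north-west: partner 0.500 equiv; second substrate 1.00 equiv; protic impurity 0.0400 mM; free catalyst 0.2 mol%; a single well-mixed tank run continuously and read at steady state, 4.0 min in it on average
- north: partner 0.500 equiv; second substrate 1.00 equiv (fed, over 4.00 min); protic impurity 0.0400 mM; free catalyst 0.2 mol%; all but second substrate at the start; second substrate goes in evenly over 4.00 min, the run ends at 4.0 min; time 4.0 min

| run | time / min | target / % | starting material / % |
|---|---|---|---|
| spring | 0.200 | 12 | 78 |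
| spring | 0.667 | 18 | 57 |
| spring | 1.00 | 24 | 49 |
| spring | 1.50 | 21 | 41 |
| spring | 2.50 | 24 | 27 |
| winter | 0.417 | 22 | 64 |
| winter | 0.667 | 21 | 57 |
| winter | 1.33 | 27 | 43 |
| winter | 2.50 | 28 | 30 |
| winter | 5.00 | 29 | 23 |
| summer | 0.417 | 24 | 61 |
| summer | 0.667 | 28 | 54 |
| summer | 1.33 | 31 | 40 |
| summer | 2.50 | 32 | 31 |
| summer | 5.00 | 32 | 20 |

(standard deviation of a reading: 2 percentage points)

- the stated concentrations are those of everything mixed, before any reaction; amounts are the same in each set-up
- the feed brings no volume worth counting
- the earlier runs were made in a closed, stirred flask

- the set-up with the highest amount of target at the outlet or at the end, in percent of the starting material put in ("none" if the first two lie within 2 percentage points) (west / north-east / north-west / north / none)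
- amount of target at the outlet or at the end, in percent of the starting material put in, west
- amount of target at the outlet or at the end, in percent of the starting material put in, north-east
- amount of target at the outlet or at the end, in percent of the starting material put in, north-west
- amount of target at the outlet or at the end, in percent of the starting material put in, north

The plateau climbs with loading, from 24% in spring to 32% in summer, so I read it as a catalyst that stops working while [starting material] remains. Divide the spring plateau by the first slope, 12% in 0.200 min, and you get 0.400 min: the working window, the time a flask needs to reach its plateau at its first rate.

But that slope rests on one reading with a scatter of 2 percentage points. Summer gives 0.556 min, and even that is shorter than the 4.0 min on offer. So I put west and north-east together at the spring plateau, 24%.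

Could partner cause the stop instead? Its 0.50 equiv is enough for 24% of target, but second substrate may consume it too, and the readings hold neither partner nor second substrate. If it does, dosing should help: at the end of the window, north has 10.0% of its second substrate in, or 13.9% by the summer window. I therefore rank north first, without a firm size.

For the north-west tank at steady state I take a working share of 9.09% of the catalyst, and that share at the first rate for 4.0 min gives the plateau times 90.9%. I guess [starting material] there near 41%, against 78% inside the window, which gives 11.5%. Partner is ignored, which is the weak point.

The forecast says north: 24.5% for west and north-east, 19% for north-west, where it stands above my figure, and 31% for north, on the ground that “Dosing the second substrate keeps SM high while partner is alive”.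

    starting material + partner + free catalyst → free catalyst + target (k = 3.40 × 10⁸ L² mol⁻² s⁻¹)
    second substrate + partner + free catalyst → free catalyst + second product (k = 1.70 × 10⁸ L² mol⁻² s⁻¹)
    2 starting material → self-condensation product (k = 26.0 L mol⁻¹ s⁻¹)
    free catalyst → spent catalyst (k = 0.0160 s⁻¹)
    second substrate + protic impurity → quenched substrate (k = 730 L mol⁻¹ s⁻¹)

The flask gives north at 30.1%, against 25.3% in west and north-east and 13.9% in north-west. At 4.00 min, north holds 0.00554 mM of second product against 0.0287 mM in west, with 10.0% of its second substrate dosed by the end of the 0.400 min window read from the spring run. Now take a flask like north with 0.12 mol% of free catalyst: hold the window, scale the slope with loading, and you expect 18.1%. It gives more than that, 22.4%, with 51% of its charged partner left.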